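## Retrosyn­thetic overview

1. The C4 ester is attached last (Steglich), and the C4 carbinol comes from a hydroxyl-directed reduction of a 3-hydroxy-azulene-4,7-dione.
2. That ene-dione is the hydrolysis product of a 4,7-dimethoxycycloheptatriene; its two enol ethers are the two methoxy groups of a hydroquinone dimethyl ether.
3. The cycloheptatriene-fused cyclopentanone comes from an intramolecular Buchner reaction of an α-methyl α-diazoketone on a 2,5-dimethoxy-4-methylphenyl ring. The five-membered ring closes in the cyclopropanation, the seven-membered ring forms by norcaradiene opening, and the quaternary C8a–CH3 is set in the same step.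
4. The diazoketone comes from an ethyl ketone, made from a tertiary β-hydroxy ester (enantioselective Reformatsky) of the aryl isopropyl ketone obtained from 2,5-dimethoxytoluene and isobutyryl chloride.

Assumption: bicyclic compounds are named with azulene locants (five-membered ring C1–C3, fusion carbons C3a and C8a, seven-membered ring C4–C8); TBS = tert-butyldimethylsilyl, p-ABSA = 4-acetamidobenzenesulfonyl azide.

## Route

Step 1
Reactants: 1 2,5-dimethoxytoluene; 2 isobutyryl chloride
Product: 3 1-(2,5-dimethoxy-4-methylphenyl)-2-methylpropan-1-one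
Conditions: Bi(OTf)3 (5 mol%), MeNO2, 50 °C
Reagents that add atoms: none
Why: Friedel–Crafts acylation goes to the ring position para to the methyl and ortho to a methoxy group (the most activated, least hindered site), and a catalytic triflate avoids the ortho-demethylation that stoichiometric AlCl3 can cause.

Step 2
Reactants: 3 1-(2,5-dimethoxy-4-methylphenyl)-2-methylpropan-1-one; 4 ethyl iodoacetate
Product: 5 ethyl (3R)-3-(2,5-dimethoxy-4-methylphenyl)-3-hydroxy-4-methylpentanoate
Conditions: Me2Zn (2 equiv), chloro[trans-N,N'-bis(3,5-di-tert-butylsalicylidene)-1,2-cyclohexanediaminato]manganese (20 mol%, one enantiomer), 4-phenylpyridine N-oxide (25 mol%), MTBE, rt; aq. NH4Cl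
Reagents that add atoms: none
Why: Catalytic enantioselective Reformatsky reaction, in which the zinc enolate made from 4 and Me2Zn adds to the ketone inside the chiral (salen)MnCl pocket, which must tell the twisted aryl group from the isopropyl group to set the tertiary carbinol as (R); the sense and ee for this hindered ketone are not known in advance, so the catalyst antipode is fixed on the first run and the ee is raised by crystallisation of 5 and by the matched catalyst of step 7.

Step 3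
Reactants: 5 ethyl (3R)-3-(2,5-dimethoxy-4-methylphenyl)-3-hydroxy-4-methylpentanoate
Product: 6 ethyl (3R)-3-(2,5-dimethoxy-4-methylphenyl)-4-methyl-3-[(trimethylsilyl)oxy]pentanoate
Conditions: 1-(trimethylsilyl)imidazole (3 equiv), CH2Cl2, rt
Reagents that add atoms: 1-(trimethylsilyl)imidazole, C[Si](C)(C)n1ccnc1
Why: O-silylation of the hindered tertiary alcohol blocks retro-aldol cleavage under the basic steps and O–H insertion of the later carbene, and the small Me3Si group falls off with dilute acid in step 8.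

Step 4
Reactants: 6 ethyl (3R)-3-(2,5-dimethoxy-4-methylphenyl)-4-methyl-3-[(trimethylsilyl)oxy]pentanoate
Product: 8 (5R)-5-(2,5-dimethoxy-4-methylphenyl)-6-methyl-5-[(trimethylsilyl)oxy]heptan-3-one, via Weinreb amide 7 (not isolated)
Conditions: MeNH(OMe)·HCl (1.5 equiv), iPrMgCl (3 equiv), THF, −20 °C; then EtMgBr (3 equiv), −20 → 0 °C; aq. NH4Cl
Reagents that add atoms: ethylmagnesium bromide, CC[Mg]Br; N,O-dimethylhydroxylamine hydrochloride, CNOC.Cl (its atoms are in 7 only)
Why: One-pot Weinreb ketone synthesis (magnesium amide aminolysis of the ester, then Grignard addition to the chelated amide) stops at the ethyl ketone.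

Step 5
Reactants: 8 (5R)-5-(2,5-dimethoxy-4-methylphenyl)-6-methyl-5-[(trimethylsilyl)oxy]heptan-3-one
Product: 10 (5R)-2-diazo-5-(2,5-dimethoxy-4-methylphenyl)-6-methyl-5-[(trimethylsilyl)oxy]heptan-3-one, via trifluoroacetyl diketone 9 (not isolated)
Conditions: LiN(SiMe3)2 (1.1 equiv), THF, −78 °C; CF3CO2CH2CF3; cold 1 M HCl wash; then p-ABSA, Et3N, H2O (1 equiv), MeCN, rt
Reagents that add atoms: 4-acetamidobenzenesulfonyl azide, CC(=O)Nc1ccc(cc1)S(=O)(=O)N=[N+]=[N-]; 2,2,2-trifluoroethyl trifluoroacetate, FC(F)(F)COC(=O)C(F)(F)F (its atoms are in 9 only)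
Why: Danheiser detrifluoroacetylative diazo transfer: kinetic enolisation takes place at the open ethyl CH2 and not at the neopentyl CH2 next to the quaternary carbinol, and the activated diketone accepts the diazo group and loses trifluoroacetyl as the sulfonamide.

Step 6
Reactants: 10 (5R)-2-diazo-5-(2,5-dimethoxy-4-methylphenyl)-6-methyl-5-[(trimethylsilyl)oxy]heptan-3-one
Product: 12 (3R,8aR)-4,7-dimethoxy-6,8a-dimethyl-3-(propan-2-yl)-3-[(trimethylsilyl)oxy]-3,8a-dihydroazulen-1(2H)-one, via norcaradiene 11 (not isolated)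
Conditions: Rh2(OAc)4 (1 mol%), CH2Cl2, 40 °C, 10 added over 2 h, acid-free work-up
Reagents that add atoms: none
Why: Intramolecular Buchner reaction (rhodium carbene cyclopropanation of the arene bond between the ipso carbon and the only free ortho carbon, then 6π norcaradiene–cycloheptatriene opening) builds both rings and the quaternary methyl centre at once; A(1,3) strain with the ortho methoxy group should put OSiMe3 in the arene plane and the isopropyl group under the ring, so the carbene methyl ends cis to OSiMe3 (8aR).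

Step 7
Reactants: 12 (3R,8aR)-4,7-dimethoxy-6,8a-dimethyl-3-(propan-2-yl)-3-[(trimethylsilyl)oxy]-3,8a-dihydroazulen-1(2H)-one
Product: 13 (1R,3R,8aR)-1-[(tert-butyldimethylsilyl)oxy]-4,7-dimethoxy-6,8a-dimethyl-3-(propan-2-yl)-3-[(trimethylsilyl)oxy]-1,2,3,8a-tetrahydroazulene
Conditions: CuCl (3 mol%), NaOtBu (3 mol%), DTBM-SEGPHOS (3 mol%, matched enantiomer), t-BuMe2SiH (1.5 equiv), toluene, 0 °C → rt
Reagents that add atoms: tert-butyldimethylsilane, C[SiH](C)C(C)(C)C
Why: Ligand-accelerated copper hydride hydrosilylation should deliver hydride to the cyclopentanone face anti to the angular methyl (the matched ligand is chosen by the large/small model, to be confirmed) and gives the (1R) alcohol directly as its TBS ether, which also removes the ketone that would let acid rearrange the cycloheptatriene to a 2-tetralone.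

Step 8
Reactants: 13 (1R,3R,8aR)-1-[(tert-butyldimethylsilyl)oxy]-4,7-dimethoxy-6,8a-dimethyl-3-(propan-2-yl)-3-[(trimethylsilyl)oxy]-1,2,3,8a-tetrahydroazulene
Product: 15 (1R,3R,3aS,4S,8aR)-1-[(tert-butyldimethylsilyl)oxy]-3,4-dihydroxy-6,8a-dimethyl-3-(propan-2-yl)-1,2,3,3a,4,8a-hexahydroazulen-7(8H)-one, via enedione 14 (not isolated)
Conditions: HCl (0.3 equiv), MeCN/H2O (20:1), 0 °C → rt; then AcOH, Me4NBH(OAc)3 (8 equiv), −30 → −20 °C
Reagents that add atoms: water, O
Why: Acid hydrolysis of both enol ethers and the Me3Si ether (C3a protonated anti to the angular methyl, expected to give the trans fusion with H next to isopropyl, which should also be the more stable one) followed in the same flask by Evans–Saksena reduction, in which the C3 hydroxyl binds boron and delivers hydride to the upper face of the C4 ketone only, giving the anti-1,3-diol (4S) and leaving the C7 enone untouched.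

Step 9
Reactants: 16 4-hydroxybenzoic acid
Product: 18 4-[(tert-butyldimethylsilyl)oxy]benzoic acid, via bis-silyl ester 17 (not isolated)
Conditions: TBSCl (2.2 equiv), imidazole (4 equiv), DMF, rt; then AcOH/THF/H2O (3:1:1), rt
Reagents that add atoms: tert-butyldimethylsilyl chloride, CC(C)(C)[Si](C)(C)Cl
Why: Silylation of phenol and acid followed by selective hydrolysis of the labile silyl ester leaves the phenol-protected acid.

Step 10
Reactants: 15 (1R,3R,3aS,4S,8aR)-1-[(tert-butyldimethylsilyl)oxy]-3,4-dihydroxy-6,8a-dimethyl-3-(propan-2-yl)-1,2,3,3a,4,8a-hexahydroazulen-7(8H)-one; 18 4-[(tert-butyldimethylsilyl)oxy]benzoic acid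
Product: 19 (1R,3R,3aS,4S,8aR)-1-[(tert-butyldimethylsilyl)oxy]-3-hydroxy-6,8a-dimethyl-7-oxo-3-(propan-2-yl)-1,2,3,3a,4,7,8,8a-octahydroazulen-4-yl 4-[(tert-butyldimethylsilyl)oxy]benzoate
Conditions: DCC (1.5 equiv), DMAP (0.5 equiv), CH2Cl2, 0 °C → rt
Reagents that add atoms: none
Why: Steglich esterification acylates the secondary allylic C4 hydroxyl, while the tertiary C3 hydroxyl does not react and C1 is already blocked as its TBS ether.

Step 11
Reactants: 19 (1R,3R,3aS,4S,8aR)-1-[(tert-butyldimethylsilyl)oxy]-3-hydroxy-6,8a-dimethyl-7-oxo-3-(propan-2-yl)-1,2,3,3a,4,7,8,8a-octahydroazulen-4-yl 4-[(tert-butyldimethylsilyl)oxy]benzoate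
Product: 20 (1R,3R,3aS,4S,8aR)-1,3-dihydroxy-6,8a-dimethyl-7-oxo-3-(propan-2-yl)-1,2,3,3a,4,7,8,8a-octahydroazulen-4-yl 4-hydroxybenzoate (CNP0199397.1)
Conditions: HF·pyridine, THF/pyridine, 0 °C → rt
Reagents that add atoms: none
Why: Fluoride desilylation removes the aryl and the secondary alkyl TBS ethers under buffered conditions that leave the ester, the tertiary alcohol and the enone intact.

## Compound list

1 | 2,5-dimethoxytoluene | COc1ccc(OC)c(C)c1 | starting material
2 | isobutyryl chloride | CC(C)C(Cl)=O | starting material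
3 | 1-(2,5-dimethoxy-4-methylphenyl)-2-methylpropan-1-one | COc1cc(C(=O)C(C)C)c(OC)cc1C | intermediate
4 | ethyl iodoacetate | CCOC(=O)CI | starting material
5 | ethyl (3R)-3-(2,5-dimethoxy-4-methylphenyl)-3-hydroxy-4-methylpentanoate | CCOC(=O)C[C@@](O)(C(C)C)c1cc(OC)c(C)cc1OC | intermediate
6 | ethyl (3R)-3-(2,5-dimethoxy-4-methylphenyl)-4-methyl-3-[(trimethylsilyl)oxy]pentanoate | CCOC(=O)C[C@@](O[Si](C)(C)C)(C(C)C)c1cc(OC)c(C)cc1OC | intermediate
7 | (3R)-3-(2,5-dimethoxy-4-methylphenyl)-N-methoxy-N,4-dimethyl-3-[(trimethylsilyl)oxy]pentanamide (Weinreb amide) | CON(C)C(=O)C[C@@](O[Si](C)(C)C)(C(C)C)c1cc(OC)c(C)cc1OC | intermediate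
8 | (5R)-5-(2,5-dimethoxy-4-methylphenyl)-6-methyl-5-[(trimethylsilyl)oxy]heptan-3-one | CCC(=O)C[C@@](O[Si](C)(C)C)(C(C)C)c1cc(OC)c(C)cc1OC | intermediate
9 | (6R)-6-(2,5-dimethoxy-4-methylphenyl)-1,1,1-trifluoro-3,7-dimethyl-6-[(trimethylsilyl)oxy]octane-2,4-dione (C3 epimers and enol forms) | CC(C(=O)C(F)(F)F)C(=O)C[C@@](O[Si](C)(C)C)(C(C)C)c1cc(OC)c(C)cc1OC | intermediate
10 | (5R)-2-diazo-5-(2,5-dimethoxy-4-methylphenyl)-6-methyl-5-[(trimethylsilyl)oxy]heptan-3-one | CC(=[N+]=[N-])C(=O)C[C@@](O[Si](C)(C)C)(C(C)C)c1cc(OC)c(C)cc1OC | intermediate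
11 | norcaradiene: 2,5-dimethoxy-4-methylcyclohexa-2,4-diene whose C1–C6 bond carries the cyclopropane carbon (CH3), with the cyclopentanone fused at C1 and that carbon; CH3 cis to OSiMe3 | COC1=CC(C)=C(OC)[C@H]2[C@]13[C@]2(C)C(=O)C[C@@]3(O[Si](C)(C)C)C(C)C | intermediate
12 | (3R,8aR)-4,7-dimethoxy-6,8a-dimethyl-3-(propan-2-yl)-3-[(trimethylsilyl)oxy]-3,8a-dihydroazulen-1(2H)-one | CC1=CC(OC)=C2[C@@](C)(C=C1OC)C(=O)C[C@@]2(O[Si](C)(C)C)C(C)C | intermediate
13 | (1R,3R,8aR)-1-[(tert-butyldimethylsilyl)oxy]-4,7-dimethoxy-6,8a-dimethyl-3-(propan-2-yl)-3-[(trimethylsilyl)oxy]-1,2,3,8a-tetrahydroazulene | CC1=CC(OC)=C2[C@@](C)(C=C1OC)[C@H](O[Si](C)(C)C(C)(C)C)C[C@@]2(O[Si](C)(C)C)C(C)C | intermediate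
14 | (1R,3R,3aR,8aR)-1-[(tert-butyldimethylsilyl)oxy]-3-hydroxy-6,8a-dimethyl-3-(propan-2-yl)-1,2,3,3a,8,8a-hexahydroazulene-4,7-dione (trans-fused) | CC1=CC(=O)[C@@H]2[C@@](C)(CC1=O)[C@H](O[Si](C)(C)C(C)(C)C)C[C@@]2(O)C(C)C | intermediate
15 | (1R,3R,3aS,4S,8aR)-1-[(tert-butyldimethylsilyl)oxy]-3,4-dihydroxy-6,8a-dimethyl-3-(propan-2-yl)-1,2,3,3a,4,8a-hexahydroazulen-7(8H)-one | CC1=C[C@H](O)[C@@H]2[C@@](C)(CC1=O)[C@H](O[Si](C)(C)C(C)(C)C)C[C@@]2(O)C(C)C | intermediate
16 | 4-hydroxybenzoic acid | OC(=O)c1ccc(O)cc1 | starting material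
17 | tert-butyldimethylsilyl 4-[(tert-butyldimethylsilyl)oxy]benzoate | CC(C)(C)[Si](C)(C)OC(=O)c1ccc(O[Si](C)(C)C(C)(C)C)cc1 | intermediate
18 | 4-[(tert-butyldimethylsilyl)oxy]benzoic acid | OC(=O)c1ccc(O[Si](C)(C)C(C)(C)C)cc1 | intermediate
19 | (1R,3R,3aS,4S,8aR)-1-[(tert-butyldimethylsilyl)oxy]-3-hydroxy-6,8a-dimethyl-7-oxo-3-(propan-2-yl)-1,2,3,3a,4,7,8,8a-octahydroazulen-4-yl 4-[(tert-butyldimethylsilyl)oxy]benzoate | CC1=C[C@H](OC(=O)c2ccc(O[Si](C)(C)C(C)(C)C)cc2)[C@@H]2[C@@](C)(CC1=O)[C@H](O[Si](C)(C)C(C)(C)C)C[C@@]2(O)C(C)C | intermediate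
20 | (1R,3R,3aS,4S,8aR)-1,3-dihydroxy-6,8a-dimethyl-7-oxo-3-(propan-2-yl)-1,2,3,3a,4,7,8,8a-octahydroazulen-4-yl 4-hydroxybenzoate | CC1=C[C@H](OC(=O)c2ccc(O)cc2)[C@@H]2[C@@](C)(CC1=O)[C@H](O)C[C@@]2(O)C(C)C | target

## Step count and risks

Total step count: 11. Longest linear sequence: 10 (steps 1–8, 10, 11; step 9 is a one-step side branch).

**Step 6 (Buchner reaction).** The α-methyl carbene may instead undergo a 1,2-hydride shift to the vinyl ketone, insert into the isopropyl C–H bond, or give the wrong C8a epimer. The fallback puts the angular methyl in after the ring expansion. It sets out from 6: Weinreb amide 7 is made as in step 4 and treated with MeMgBr to give (4R)-4-(2,5-dimethoxy-4-methylphenyl)-5-methyl-4-[(trimethylsilyl)oxy]hexan-2-one F1. Trifluoroacetylation (LiN(SiMe3)2, CF3CO2CH2CF3) gives (6R)-6-(2,5-dimethoxy-4-methylphenyl)-1,1,1-trifluoro-7-methyl-6-[(trimethylsilyl)oxy]octane-2,4-dione F2, and p-ABSA/Et3N converts it into the terminal diazoketone (4R)-1-diazo-4-(2,5-dimethoxy-4-methylphenyl)-5-methyl-4-[(trimethylsilyl)oxy]hexan-2-one F3, the best-precedented substrate class for this ring expansion. Rh2(OAc)4 in CH2Cl2 then gives, through the norcaradiene F4, (3R,8aR)-4,7-dimethoxy-6-methyl-3-(propan-2-yl)-3-[(trimethylsilyl)oxy]-3,8a-dihydroazulen-1(2H)-one F5. Its extended enolate (LiN(SiMe3)2, THF, −78 °C) is methylated at C8a with MeI from the face away from the isopropyl group, which returns the route at 12.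

**Step 8 (hydrolysis and directed reduction).** The β-hydroxy ene-dione 14 can lose water or undergo retro-aldol cleavage, the ring fusion may not come out trans, and the borohydride may be unselective. The fallback replaces the hydroxyl-delivered hydride by external hydride plus inversion. It sets out from 13: the same acid hydrolysis is stopped by a buffered work-up and 14 is isolated quickly. Chelation-controlled reduction with Zn(BH4)2 (Et2O, −40 °C; zinc bridges the C3 hydroxyl and the C4 ketone, hydride enters from the open lower face) gives the C4 epimer (1R,3R,3aS,4R,8aR)-1-[(tert-butyldimethylsilyl)oxy]-3,4-dihydroxy-6,8a-dimethyl-3-(propan-2-yl)-1,2,3,3a,4,8a-hexahydroazulen-7(8H)-one F6. Mitsunobu esterification with 18 (PPh3, DIAD, toluene, 0 °C) inverts C4 and returns the route at 19, bypassing 15.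

**Step 2 (enantioselective Reformatsky).** The hindered ortho-methoxyaryl isopropyl ketone may react slowly or with low ee. The fallback is a classical resolution. It sets out from 3: zinc dust and ethyl bromoacetate (THF, reflux) give racemic ethyl 3-(2,5-dimethoxy-4-methylphenyl)-3-hydroxy-4-methylpentanoate F7, and LiOH (THF/H2O) gives racemic 3-(2,5-dimethoxy-4-methylphenyl)-3-hydroxy-4-methylpentanoic acid F8. Crystallisation of its salt with 1-phenylethylamine (whichever enantiomer gives the less soluble salt of the wanted acid) and acidification gives (3R)-3-(2,5-dimethoxy-4-methylphenyl)-3-hydroxy-4-methylpentanoic acid F9. Esterification with EtI and K2CO3 in DMF returns the route at 5.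

## Further compounds

F1 | step 6 | (4R)-4-(2,5-dimethoxy-4-methylphenyl)-5-methyl-4-[(trimethylsilyl)oxy]hexan-2-one | CC(=O)C[C@@](O[Si](C)(C)C)(C(C)C)c1cc(OC)c(C)cc1OC
F2 | step 6 | (6R)-6-(2,5-dimethoxy-4-methylphenyl)-1,1,1-trifluoro-7-methyl-6-[(trimethylsilyl)oxy]octane-2,4-dione | O=C(CC(=O)C[C@@](O[Si](C)(C)C)(C(C)C)c1cc(OC)c(C)cc1OC)C(F)(F)F
F3 | step 6 | (4R)-1-diazo-4-(2,5-dimethoxy-4-methylphenyl)-5-methyl-4-[(trimethylsilyl)oxy]hexan-2-one | [N-]=[N+]=CC(=O)C[C@@](O[Si](C)(C)C)(C(C)C)c1cc(OC)c(C)cc1OC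
F4 | step 6 | norcaradiene from F3 (cyclopropane CH across the former ipso and C6 carbons, H cis to OSiMe3) | COC1=CC(C)=C(OC)[C@H]2[C@]13[C@@H]2C(=O)C[C@@]3(O[Si](C)(C)C)C(C)C
F5 | step 6 | (3R,8aR)-4,7-dimethoxy-6-methyl-3-(propan-2-yl)-3-[(trimethylsilyl)oxy]-3,8a-dihydroazulen-1(2H)-one | CC1=CC(OC)=C2[C@@H](C=C1OC)C(=O)C[C@@]2(O[Si](C)(C)C)C(C)C
F6 | step 8 | (1R,3R,3aS,4R,8aR)-1-[(tert-butyldimethylsilyl)oxy]-3,4-dihydroxy-6,8a-dimethyl-3-(propan-2-yl)-1,2,3,3a,4,8a-hexahydroazulen-7(8H)-one | CC1=C[C@@H](O)[C@@H]2[C@@](C)(CC1=O)[C@H](O[Si](C)(C)C(C)(C)C)C[C@@]2(O)C(C)C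
F7 | step 2 | racemic ethyl 3-(2,5-dimethoxy-4-methylphenyl)-3-hydroxy-4-methylpentanoate | CCOC(=O)CC(O)(C(C)C)c1cc(OC)c(C)cc1OC
F8 | step 2 | racemic 3-(2,5-dimethoxy-4-methylphenyl)-3-hydroxy-4-methylpentanoic acid | OC(=O)CC(O)(C(C)C)c1cc(OC)c(C)cc1OC
F9 | step 2 | (3R)-3-(2,5-dimethoxy-4-methylphenyl)-3-hydroxy-4-methylpentanoic acid | OC(=O)C[C@@](O)(C(C)C)c1cc(OC)c(C)cc1OC
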